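**Strategy**

The cyclohexane ring (C1 carries the oxane, C2 the hydroxyl, C4 methyl and chlorine, C5 bromine) is cut at C1–C2 and C3–C4. This leaves an acyclic (E,E)-dienol holding C1, C6, C5, C4 and the whole side chain, and a vinyl unit for C2–C3. The route exploits the 1,3 relationship between the C2 hydroxyl and the tertiary oxygen on oxane carbon C2′: a vinylboronate is tethered to that oxygen, an intramolecular Diels–Alder reaction forms both ring bonds with regio- and stereocontrol, and oxidation of the C–B bond gives the C2 hydroxyl. Bromoetherification then closes the oxane ring; the ring halogens follow from an epoxide through a 1,2-bromine shift.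

Key step: step 5

Remark on numbering: C3 and C6 are the ring methylene carbons. C2′ (tertiary carbinol carbon bonded to C1), C3′ (acetoxy carbon), C4′, C5′ and C6′ (prenyl alkene carbons, C6′ with two methyl groups) are the carbons of the later oxane ring. The target is taken as (2S,3S,5S) in the oxane and (1S,2R,4R,5R) in the cyclohexane, as the SMILES encodes.

**Route**

Step 1
Reactants: 1 6-methylhept-5-en-2-one
Product: 3 (3S)-3-hydroxy-6-methylhept-5-en-2-one, via aminoxy ketone 2 (not isolated)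
Conditions: D-proline (cat.), PhNO (slow addition), DMSO, rt; then Zn, AcOH, THF, 0 °C
Reagents that add atoms: nitrosobenzene O=Nc1ccccc1
Why: Proline-catalysed α-aminoxylation (O-selective nitroso aldol reaction) should run through the more substituted enamine, the carboxylic acid of D-proline steering nitrosobenzene to the face that gives the 3S centre, and zinc then cleaves the N–O bond without touching that centre.

Step 2
Reactants: 3 (3S)-3-hydroxy-6-methylhept-5-en-2-one
Product: 4 (3S,4S)-3,7-dimethylocta-1,6-diene-3,4-diol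
Conditions: CH2=CHMgBr (3 equiv), THF, −78 → 0 °C; then H2O
Reagents that add atoms: vinylmagnesium bromide C=C[Mg]Br
Why: Chelation-controlled Grignard addition: the magnesium alkoxide formed by the first equivalent holds the ketone in a five-membered chelate and vinyl adds to the face opposite the prenyl-bearing CH2 group, which sets the tertiary carbinol centre as 3S.

Step 3
Reactants: 4 (3S,4S)-3,7-dimethylocta-1,6-diene-3,4-diol and 5 (1E)-1-bromoprop-1-ene
Product: 6 (2E,4E,6S,7S)-6,10-dimethylundeca-2,4,9-triene-6,7-diol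
Conditions: Pd(OAc)2 (cat.), Bu4NCl, K2CO3, DMF, 40 °C (sealed tube)
Reagents that add atoms: none
Why: Heck reaction under ligand-free phase-transfer conditions: the alkenylpalladium species adds to the terminal vinyl carbon and β-hydride elimination, possible only away from the fully substituted carbinol carbon, should give the E,E-diene with the bromoalkene geometry retained while the trisubstituted alkene stays inert.

Step 4
Reactants: 6 (2E,4E,6S,7S)-6,10-dimethylundeca-2,4,9-triene-6,7-diol
Product: 7 (2E,4E,6S,7S)-6-hydroxy-6,10-dimethylundeca-2,4,9-trien-7-yl acetate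
Conditions: Ac2O, pyridine, DMAP (cat.), CH2Cl2, 0 °C
Reagents that add atoms: acetic anhydride CC(=O)OC(C)=O
Why: Nucleophile-catalysed acetylation should take the secondary hydroxyl only, because the tertiary dienylic hydroxyl is too hindered, and this leaves the tether site free.

Step 5
Reactants: 7 (2E,4E,6S,7S)-6-hydroxy-6,10-dimethylundeca-2,4,9-trien-7-yl acetate and 8 dibutyl ethenylboronate
Product: 12 (2S,3S)-2-hydroxy-2-[(1S,4S,6R)-6-hydroxy-4-methylcyclohex-2-en-1-yl]-6-methylhept-5-en-3-yl acetate, via mixed boronate 9 (not isolated), via oxaborolane cycloadduct 10 (not isolated), via cyclic borate 11 (not isolated)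
Conditions: 8 (1.5 equiv), BHT (cat.), toluene, 110 °C with removal of BuOH, then 140 °C (sealed tube); then Me3NO, THF, 65 °C; aqueous work-up
Reagents that add atoms: trimethylamine N-oxide C[N+](C)(C)[O-]
Why: Transesterification of the tertiary hydroxyl of 7 with 8 gives mixed boronate 9, whose vinyl group then adds across the (E,E)-diene in a concerted, suprafacial intramolecular Diels–Alder reaction, the boron-tethered cycloaddition known for dienols and alkenylboronic esters. The cyclohexene ring is closed by the [4+2] cycloaddition itself (C1–C2 and C3–C4 form together), and the 1,2-oxaborolane ring closes in the fused mode because the three-atom C2′–O–B tether lets the boron-bearing carbon reach only C1, which fixes the regiochemistry. C2 is set by the endo position of the trigonal boron (cis ring fusion, favoured by the planar C–B–O unit and by overlap of the empty boron orbital with the diene) and is kept when Me3NO migrates carbon from boron to oxygen with retention; C4 follows from the E geometry of the diene and is erased later. C1 is set relative to C2′ by π-facial selection: in the fused transition structure the C2′ methyl lies next to C6 and the larger acetoxy-prenyl chain points to the convex face. The step needs endo over exo closure and one diene face, both secured by the short tether on the quaternary carbinol centre, and hydrolysis of cyclic borate 11 on work-up should release diol 12.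

Step 6
Reactants: 12 (2S,3S)-2-hydroxy-2-[(1S,4S,6R)-6-hydroxy-4-methylcyclohex-2-en-1-yl]-6-methylhept-5-en-3-yl acetate
Product: 13 (2S,3S)-2-[(1S,4S,6R)-6-{[tert-butyl(dimethyl)silyl]oxy}-4-methylcyclohex-2-en-1-yl]-2-hydroxy-6-methylhept-5-en-3-yl acetate
Conditions: TBSOTf (1.1 equiv), 2,6-lutidine, CH2Cl2, −78 °C
Reagents that add atoms: tert-butyldimethylsilyl triflate CC(C)(C)[Si](C)(C)OS(=O)(=O)C(F)(F)F
Why: Silylation at low temperature should take the secondary C2 hydroxyl and leave the tertiary C2′ hydroxyl free; the bulky axial silyl ether later shields one face of the ring.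

Step 7
Reactants: 13 (2S,3S)-2-[(1S,4S,6R)-6-{[tert-butyl(dimethyl)silyl]oxy}-4-methylcyclohex-2-en-1-yl]-2-hydroxy-6-methylhept-5-en-3-yl acetate
Product: 14 (2S,3S,5S)-5-bromo-2-[(1S,4S,6R)-6-{[tert-butyl(dimethyl)silyl]oxy}-4-methylcyclohex-2-en-1-yl]-2,6,6-trimethyloxan-3-yl acetate
Conditions: NBS, (CF3)2CHOH, −20 °C
Reagents that add atoms: N-bromosuccinimide O=C1CCC(=O)N1Br
Why: Bromoetherification: the bromonium ion forms on the electron-rich trisubstituted alkene (the disubstituted ring alkene reacts more slowly) and the tertiary hydroxyl captures it at C6′ in a 6-endo, Markovnikov sense through a chair transition structure with the cyclohexenyl group on C2′ equatorial and the C2′ methyl axial, which should place bromine equatorial and set C5′ as S.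

Step 8
Reactants: 14 (2S,3S,5S)-5-bromo-2-[(1S,4S,6R)-6-{[tert-butyl(dimethyl)silyl]oxy}-4-methylcyclohex-2-en-1-yl]-2,6,6-trimethyloxan-3-yl acetate
Product: 15 (2S,3S,5S)-5-bromo-2-[(1S,6R)-6-{[tert-butyl(dimethyl)silyl]oxy}-4-methylcyclohex-3-en-1-yl]-2,6,6-trimethyloxan-3-yl acetate
Conditions: [Ir(cod)(PMePh2)2]PF6 (cat., activated with H2, then degassed), THF, 40 °C
Reagents that add atoms: none
Why: Iridium hydride-mediated 1,3-hydrogen shift through a π-allyl intermediate should move the disubstituted C5=C6 alkene to the more stable trisubstituted C4=C5 position, because the C4 hydrogen is abstracted in preference to the hindered C1 hydrogen and the trisubstituted product binds the cationic catalyst poorly.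

Step 9
Reactants: 15 (2S,3S,5S)-5-bromo-2-[(1S,6R)-6-{[tert-butyl(dimethyl)silyl]oxy}-4-methylcyclohex-3-en-1-yl]-2,6,6-trimethyloxan-3-yl acetate
Product: 16 (2S,3S,5S)-5-bromo-2-[(1S,3S,4R,6R)-4-{[tert-butyl(dimethyl)silyl]oxy}-6-methyl-7-oxabicyclo[4.1.0]heptan-3-yl]-2,6,6-trimethyloxan-3-yl acetate
Conditions: mCPBA, NaHCO3, CH2Cl2, 0 °C
Reagents that add atoms: 3-chloroperoxybenzoic acid OOC(=O)c1cccc(Cl)c1
Why: Prilezhaev epoxidation: the axial C2 silyloxy group, 1,3 to C4, shields the face that carries the C1 substituent, so oxygen should be delivered to the opposite face.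

Step 10
Reactants: 16 (2S,3S,5S)-5-bromo-2-[(1S,3S,4R,6R)-4-{[tert-butyl(dimethyl)silyl]oxy}-6-methyl-7-oxabicyclo[4.1.0]heptan-3-yl]-2,6,6-trimethyloxan-3-yl acetate
Product: 17 (2S,3S,5S)-5-bromo-2-[(1S,2R,4S,5S)-4-bromo-2-{[tert-butyl(dimethyl)silyl]oxy}-5-hydroxy-4-methylcyclohexyl]-2,6,6-trimethyloxan-3-yl acetate
Conditions: HBr (33% in AcOH, 1.1 equiv), CH2Cl2, −40 °C
Reagents that add atoms: hydrogen bromide Br
Why: Acid-promoted trans-diaxial opening of the trisubstituted epoxide should occur at the tertiary carbon C4 with inversion, putting bromine on the face of the C1 substituent and the C5 hydroxyl on the opposite face; the regioisomeric trans-bromohydrin would lead to the same bromonium ion in step 11.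

Step 11
Reactants: 17 (2S,3S,5S)-5-bromo-2-[(1S,2R,4S,5S)-4-bromo-2-{[tert-butyl(dimethyl)silyl]oxy}-5-hydroxy-4-methylcyclohexyl]-2,6,6-trimethyloxan-3-yl acetate
Product: 20 (2S,3S,5S)-5-bromo-2-[(1S,2R,4R,5R)-5-bromo-2-{[tert-butyl(dimethyl)silyl]oxy}-4-chloro-4-methylcyclohexyl]-2,6,6-trimethyloxan-3-yl acetate, via chlorosulfite 18 (not isolated), via bromonium chloride 19 (not isolated)
Conditions: SOCl2, pyridine, CH2Cl2, −20 °C → rt
Reagents that add atoms: thionyl chloride O=S(Cl)Cl
Why: Ionisation of chlorosulfite 18 is assisted by the antiperiplanar C4 bromine (neighbouring-group participation), and chloride should open the unsymmetrical bromonium ion 19 at the tertiary carbon C4 from the opposite face, so that bromine ends on C5 and chlorine on C4, trans to each other, each centre being set by one inversion.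

Step 12
Reactants: 20 (2S,3S,5S)-5-bromo-2-[(1S,2R,4R,5R)-5-bromo-2-{[tert-butyl(dimethyl)silyl]oxy}-4-chloro-4-methylcyclohexyl]-2,6,6-trimethyloxan-3-yl acetate
Product: 21 (2S,3S,5S)-5-bromo-2-[(1S,2R,4R,5R)-5-bromo-4-chloro-2-hydroxy-4-methylcyclohexyl]-2,6,6-trimethyloxan-3-yl acetate
Conditions: HF·pyridine, THF, 0 °C → rt
Reagents that add atoms: none
Why: Fluoride-driven cleavage of the silyl ether (Si–F bond formation) should free the C2 hydroxyl under conditions that leave the acetate, the oxane and both alkyl halides untouched.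

**Compound list**

1 | 6-methylhept-5-en-2-one | CC(=O)CCC=C(C)C | starting material
2 | (3S)-3-(anilinooxy)-6-methylhept-5-en-2-one | CC(=O)[C@@H](ONc1ccccc1)CC=C(C)C | intermediate
3 | (3S)-3-hydroxy-6-methylhept-5-en-2-one | CC(=O)[C@@H](O)CC=C(C)C | intermediate
4 | (3S,4S)-3,7-dimethylocta-1,6-diene-3,4-diol | C=C[C@](C)(O)[C@@H](O)CC=C(C)C | intermediate
5 | (1E)-1-bromoprop-1-ene | C/C=C/Br | starting material
6 | (2E,4E,6S,7S)-6,10-dimethylundeca-2,4,9-triene-6,7-diol | C/C=C/C=C/[C@](C)(O)[C@@H](O)CC=C(C)C | intermediate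
7 | (2E,4E,6S,7S)-6-hydroxy-6,10-dimethylundeca-2,4,9-trien-7-yl acetate | C/C=C/C=C/[C@](C)(O)[C@@H](OC(C)=O)CC=C(C)C | intermediate
8 | dibutyl ethenylboronate | C=CB(OCCCC)OCCCC | starting material
9 | butyl (2E,4E,6S,7S)-7-acetoxy-6,10-dimethylundeca-2,4,9-trien-6-yl ethenylboronate (mixed boronate) | C/C=C/C=C/[C@](C)(OB(C=C)OCCCC)[C@@H](OC(C)=O)CC=C(C)C | intermediate
10 | (1S)-1-[(3S,3aR,6S,7aR)-1-butoxy-3,6-dimethyl-1,3,3a,6,7,7a-hexahydro-2,1-benzoxaborol-3-yl]-4-methylpent-3-en-1-yl acetate (cis-fused oxaborolane cycloadduct) | CC(=O)O[C@@H](CC=C(C)C)[C@@]2(C)OB(OCCCC)[C@@H]3C[C@H](C)C=C[C@H]23 | intermediate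
11 | (1S)-1-[(4S,4aS,7S,8aR)-2-butoxy-4,7-dimethyl-4a,7,8,8a-tetrahydro-4H-1,3,2-benzodioxaborinin-4-yl]-4-methylpent-3-en-1-yl acetate (cyclic borate) | CC(=O)O[C@@H](CC=C(C)C)[C@@]2(C)OB(OCCCC)O[C@@H]3C[C@H](C)C=C[C@H]23 | intermediate
12 | (2S,3S)-2-hydroxy-2-[(1S,4S,6R)-6-hydroxy-4-methylcyclohex-2-en-1-yl]-6-methylhept-5-en-3-yl acetate | CC(=O)O[C@@H](CC=C(C)C)[C@@](C)(O)[C@H]1C=C[C@@H](C)C[C@H]1O | intermediate
13 | (2S,3S)-2-[(1S,4S,6R)-6-{[tert-butyl(dimethyl)silyl]oxy}-4-methylcyclohex-2-en-1-yl]-2-hydroxy-6-methylhept-5-en-3-yl acetate | CC(=O)O[C@@H](CC=C(C)C)[C@@](C)(O)[C@H]1C=C[C@@H](C)C[C@H]1O[Si](C)(C)C(C)(C)C | intermediate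
14 | (2S,3S,5S)-5-bromo-2-[(1S,4S,6R)-6-{[tert-butyl(dimethyl)silyl]oxy}-4-methylcyclohex-2-en-1-yl]-2,6,6-trimethyloxan-3-yl acetate | CC(=O)O[C@H]1C[C@H](Br)C(C)(C)O[C@@]1(C)[C@H]1C=C[C@@H](C)C[C@H]1O[Si](C)(C)C(C)(C)C | intermediate
15 | (2S,3S,5S)-5-bromo-2-[(1S,6R)-6-{[tert-butyl(dimethyl)silyl]oxy}-4-methylcyclohex-3-en-1-yl]-2,6,6-trimethyloxan-3-yl acetate | CC(=O)O[C@H]1C[C@H](Br)C(C)(C)O[C@@]1(C)[C@H]1CC=C(C)C[C@H]1O[Si](C)(C)C(C)(C)C | intermediate
16 | (2S,3S,5S)-5-bromo-2-[(1S,3S,4R,6R)-4-{[tert-butyl(dimethyl)silyl]oxy}-6-methyl-7-oxabicyclo[4.1.0]heptan-3-yl]-2,6,6-trimethyloxan-3-yl acetate | CC(=O)O[C@H]1C[C@H](Br)C(C)(C)O[C@@]1(C)[C@H]1C[C@@H]2O[C@]2(C)C[C@H]1O[Si](C)(C)C(C)(C)C | intermediate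
17 | (2S,3S,5S)-5-bromo-2-[(1S,2R,4S,5S)-4-bromo-2-{[tert-butyl(dimethyl)silyl]oxy}-5-hydroxy-4-methylcyclohexyl]-2,6,6-trimethyloxan-3-yl acetate | CC(=O)O[C@H]1C[C@H](Br)C(C)(C)O[C@@]1(C)[C@H]1C[C@H](O)[C@@](C)(Br)C[C@H]1O[Si](C)(C)C(C)(C)C | intermediate
18 | chlorosulfite of 17 (C5 hydroxyl as O–S(O)Cl) | CC(=O)O[C@H]1C[C@H](Br)C(C)(C)O[C@@]1(C)[C@H]1C[C@H](OS(=O)Cl)[C@@](C)(Br)C[C@H]1O[Si](C)(C)C(C)(C)C | intermediate
19 | bromonium chloride (bromine bridging C4 and C5 on the face of the C1 substituent, chloride counter-ion) | CC(=O)O[C@H]1C[C@H](Br)C(C)(C)O[C@@]1(C)[C@H]1C[C@H]2[Br+][C@@]2(C)C[C@H]1O[Si](C)(C)C(C)(C)C.[Cl-] | intermediate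
20 | (2S,3S,5S)-5-bromo-2-[(1S,2R,4R,5R)-5-bromo-2-{[tert-butyl(dimethyl)silyl]oxy}-4-chloro-4-methylcyclohexyl]-2,6,6-trimethyloxan-3-yl acetate | CC(=O)O[C@H]1C[C@H](Br)C(C)(C)O[C@@]1(C)[C@H]1C[C@@H](Br)[C@](C)(Cl)C[C@H]1O[Si](C)(C)C(C)(C)C | intermediate
21 | (2S,3S,5S)-5-bromo-2-[(1S,2R,4R,5R)-5-bromo-4-chloro-2-hydroxy-4-methylcyclohexyl]-2,6,6-trimethyloxan-3-yl acetate | CC(=O)O[C@H]1C[C@H](Br)C(C)(C)O[C@@]1(C)[C@H]1C[C@@H](Br)[C@](C)(Cl)C[C@H]1O | target

**Step count and risks**

Total steps: 12. Longest linear sequence: 12 steps (1 → 21; compounds 5 and 8 are purchased).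

Steps most likely to fail:

Step 5. The hindered tertiary hydroxyl may exchange onto boron incompletely, the tertiary dienylic borate may ionise or eliminate on heating, and exo closure would give the wrong configuration at C2. The fallback sets out from 7 and uses a silicon tether with a later correction at C2. Chloro(dimethyl)vinylsilane with imidazole and DMAP should give the vinylsilyl ether F1. Heating in toluene at about 180 °C should give the bicyclic siloxane cycloadduct F2, for which exo closure (silicon trans to the side chain) is expected. Tamao oxidation (H2O2, KF, KHCO3) should then give the C2-epimeric diol F3. Dess–Martin periodinane should oxidise it to the ketone F4, and LiBH(s-Bu)3 at −78 °C should deliver hydride anti to the C1 substituent to give the cis alcohol, which returns to the route at 12.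

Step 8. The double bond may migrate past C4=C5 (toward C3 and the silyl enol ether) or toward C1, or not move at all. The fallback sets out from 14. mCPBA should epoxidise the C5=C6 alkene on the face away from the C1 and C4 substituents to give the epoxide F5. Diethylaluminium 2,2,6,6-tetramethylpiperidide should remove the C4 hydrogen syn to the epoxide oxygen and give the allylic alcohol F6 with the C4=C5 alkene in place. Acetylation should give the allylic acetate F7. Pd(PPh3)4 with Bu3SnH should then deliver hydride to the less substituted C6 end of the π-allyl complex, which returns to the route at 15.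

Step 11. Chloride may open the bromonium ion at the secondary carbon (no bromine shift) or displace the chlorosulfite directly with inversion. The fallback sets out from 15 and puts bromine on C5 by direct substitution. OsO4 (cat.) with N-methylmorpholine N-oxide should dihydroxylate the alkene anti to the axial silyloxy group to give the cis-diol F8. SOCl2 with Et3N, then RuCl3 (cat.) with NaIO4, should give the cyclic sulfate F9. LiBr should open it at the secondary carbon C5 with inversion, and acidic hydrolysis of the sulfate ester should give the bromohydrin F10 with a tertiary C4 hydroxyl. SOCl2 with catalytic TiCl4 should replace that hydroxyl by chloride with retention, which returns to the route at 20.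

Further compounds
F1 | step 5 | (2E,4E,6S,7S)-6-{[ethenyl(dimethyl)silyl]oxy}-6,10-dimethylundeca-2,4,9-trien-7-yl acetate | C/C=C/C=C/[C@](C)(O[Si](C)(C)C=C)[C@@H](OC(C)=O)CC=C(C)C
F2 | step 5 | bicyclic siloxane cycloadduct (1,1,3,6-tetramethyl-hexahydro-2,1-benzoxasilole with the acetoxy-prenyl chain on C3, silicon trans to that chain at the ring fusion) | CC(=O)O[C@@H](CC=C(C)C)[C@@]2(C)O[Si](C)(C)[C@H]3C[C@H](C)C=C[C@H]23
F3 | step 5 | (2S,3S)-2-hydroxy-2-[(1S,4S,6S)-6-hydroxy-4-methylcyclohex-2-en-1-yl]-6-methylhept-5-en-3-yl acetate | CC(=O)O[C@@H](CC=C(C)C)[C@@](C)(O)[C@H]1C=C[C@@H](C)C[C@@H]1O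
F4 | step 5 | (2S,3S)-2-hydroxy-6-methyl-2-[(1R,4S)-4-methyl-6-oxocyclohex-2-en-1-yl]hept-5-en-3-yl acetate | CC(=O)O[C@@H](CC=C(C)C)[C@@](C)(O)[C@H]1C=C[C@@H](C)CC1=O
F5 | step 8 | C5–C6 epoxide of 14 (oxygen anti to the C1 and C4 substituents) | CC(=O)O[C@H]1C[C@H](Br)C(C)(C)O[C@@]1(C)[C@H]1[C@@H]2O[C@@H]2[C@@H](C)C[C@H]1O[Si](C)(C)C(C)(C)C
F6 | step 8 | allylic alcohol (C6 hydroxyl, C4=C5 alkene) | CC(=O)O[C@H]1C[C@H](Br)C(C)(C)O[C@@]1(C)[C@H]1[C@H](O)C=C(C)C[C@H]1O[Si](C)(C)C(C)(C)C
F7 | step 8 | allylic acetate (C6 acetoxy, C4=C5 alkene) | CC(=O)O[C@H]1C[C@H](Br)C(C)(C)O[C@@]1(C)[C@H]1[C@H](OC(C)=O)C=C(C)C[C@H]1O[Si](C)(C)C(C)(C)C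
F8 | step 11 | cis-4,5-diol of 15 (both hydroxyls anti to the C1 substituent) | CC(=O)O[C@H]1C[C@H](Br)C(C)(C)O[C@@]1(C)[C@H]1C[C@H](O)[C@](C)(O)C[C@H]1O[Si](C)(C)C(C)(C)C
F9 | step 11 | cyclic sulfate of the 4,5-diol | CC(=O)O[C@H]1C[C@H](Br)C(C)(C)O[C@@]1(C)[C@H]1C[C@@H]2OS(=O)(=O)O[C@]2(C)C[C@H]1O[Si](C)(C)C(C)(C)C
F10 | step 11 | (2S,3S,5S)-5-bromo-2-[(1S,2R,4R,5R)-5-bromo-2-{[tert-butyl(dimethyl)silyl]oxy}-4-hydroxy-4-methylcyclohexyl]-2,6,6-trimethyloxan-3-yl acetate | CC(=O)O[C@H]1C[C@H](Br)C(C)(C)O[C@@]1(C)[C@H]1C[C@@H](Br)[C@](C)(O)C[C@H]1O[Si](C)(C)C(C)(C)C
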